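**Convention:** positions are given in flavanone numbering (O1, C2–C8a; rings A, B, C) also for the pyrone and open-chain precursors, by the atom each position becomes; commercial solutions of LiN(i-Pr)2, i-PrMgCl and Mg(OMe)2 are assumed.

## The problem

Sophoraflavanone A (17) is a flavanone: the phloroglucinol-type ring A is fused through C4a–C8a to the dihydropyranone ring C, the 4-hydroxyphenyl ring B sits on C2, and a geranyl chain sits on C8, between the O1-bearing C8a and the 7-hydroxyl. The only stereocentre is C2 (S). It is benzylic, carries O1 and lies β to the C4 ketone, so nothing else in the molecule can direct it; it must be set by a reagent and then kept away from conditions that break the C2–O1 bond. Base breaks that bond by retro-oxa-Michael opening of ring C to an achiral chalcone, and acid can do so by ionising the para-oxygenated benzylic ether. The open chalcone is also a constitutional hazard, because it can re-close through the other ortho oxygen of ring A and give the 6-geranyl isomer; the synthesis therefore has to decide which of two nearly equivalent ring-A oxygens becomes O1. The geranyl chain has two trisubstituted alkenes, one of them the (E)-alkene next to the ring, which rule out hydrogenolysis, strong Brønsted or Lewis acids and electrophilic oxidants, and three phenols must be carried, one chelated to the ketone. The feature that invites a short solution is the pattern of ring A: C5, C7 and C8a carry oxygen, C4a carries the acyl carbon C4 and C8 carries the geranyl carbon. This is exactly what results when a chain C8a(ester)–C8(geranyl)–C7(=O)–C6–C5(=O)–C4a–C4(=O) folds by Claisen condensation of C4a onto C8a, and such a 2-geranyl-3,5,7-triketo ester can be stored as a 4-hydroxy-2-pyrone.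

## Retrosynthesis

**17 from 16.** Three phenolic O–CH2OMe bonds are cut. Methoxymethyl ethers are chosen because they survive amide bases, Mg(OMe)2 and fluoride. Benzyl ethers would need hydrogenolysis, which the alkenes forbid, and aryl silyl ethers would not survive methoxide. The forward step is a mild acetal exchange in which ring C is not exposed to base.

**16 from 15.** The O1–C2 bond is cut. The neighbouring way of making this bond, oxa-Michael closure of a 2'-hydroxychalcone, is reversible, has a racemic background path and cannot tell the two ortho oxygens apart. The bond is therefore made by intramolecular Mitsunobu displacement at a carbinol of fixed configuration: (R)-15 closes with inversion to (2S)-16. Compound 15 is an open-chain β-hydroxy ketone with exactly one free phenol, the one flanked by geranyl and the carbonyl. The forward step must proceed by clean SN2 displacement without ionisation of the benzylic centre.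

**15 from 14 from 13.** Only protecting-group bonds are cut: the carbinol silyl ether (15 from 14) and two ring-A methoxymethyl ethers (14 from 13). The silyl ether stays on until just before ring closure because it blocks retro-aldol cleavage and dehydration in every basic step. The forward protection has to separate the two ortho phenols of 13 by their steric surroundings.

**13 from 11 (through 12).** The C4a–C8a bond is cut and ring A disappears. The alternative ring-A cut, C4–C4a by acylation of a preformed geranylphloroglucinol, needs a Lewis acid next to the geranyl chain and a regiocontrolled geranylation of a symmetric arene. The Claisen cut instead places the geranyl carbon between two carbonyls of a chain, where its position on the future ring is fixed by connectivity. The chain is masked as pyrone 11 and released as triketo ester 12 only in the folding flask. The literal biomimetic cinnamoyl side chain is deliberately replaced by a saturated chain carrying the silyloxy carbinol, because a folded product with an enone and two free ortho phenols would close at once to racemic 6- and 8-geranyl flavanones. The forward step must fold in the Claisen mode and not in the aldol mode.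

**11 from 9 and 6.** The C4–C4a bond, between the 6-methyl carbon of pyrone 9 and the acyl carbon of amide 6, is cut. This splits the molecule into a geranyl pyrone and a chiral three-carbon aryl unit of similar size. The forward step is acylation of the dianion of 9 at its terminal carbon by a Weinreb amide, which stops at the ketone stage.

**9 from 7 and 8.** The bond between C8 and the geranyl CH2 is cut. Triacetic acid lactone 7 and geraniol 8 are both articles of commerce. The forward step is a palladium-catalysed allylation at the pyrone C3 carbon, and it must give the linear (E) product.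

**6 from 5, 4, 3, 2 and 1.** The N-acyl bond (6, 5 from 4), the carbinol C–H bond (4 from 3) and the C3–C4 bond (3 from 2) are cut, back to 4'-hydroxyacetophenone 1. The stereocentre is set by asymmetric transfer hydrogenation of the aryl β-keto ester 3, a reduction with a predictable facial rule for aryl ketones. This was preferred over an auxiliary-based acetate aldol because it is catalytic.

## Roads not taken

**Alternative 1:** The cut is C4–C4a, made last. Acid A1, in which the aryl ether O1–C2 and the stereocentre already exist, would be activated as its acyl chloride and closed by Friedel–Crafts acylation with a mild Lewis acid at low temperature to give flavanone A2.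
- Merits: A1 has only one free ring carbon ortho to the ether oxygen, so the 8- versus 6-geranyl question cannot arise at ring closure. In this respect it is better than the chosen plan, which must separate two ortho phenols by protection. The ring is nucleophilic enough for gentle activation, and the ring-B pivalate damps benzylic ionisation.
- Weak points: a Lewis acid and an acylium-type species meet the geranyl diene (cation–olefin cyclisation, hydrochlorination) and aryl silyl ethers. β-Aryloxy acyl chlorides can lose the phenoxide by E1cB. Building A1 needs an intermolecular etherification, with inversion, of a hindered geranyl-flanked phenol at a benzylic carbinol, and its phenol component still needs one of three hydroxyls singled out. The pivalate must finally be removed by a nucleophilic base, the condition that opens ring C.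
- Comparison: against the regiochemical advantage of A2, the chosen plan sets ring-A formation under base only, never exposing geranyl to a Lewis acid, and an intramolecular rather than intermolecular displacement at the benzylic centre.

**Alternative 2:** The cuts are C8–C8a and C4a–C5. Diene A4, carrying the geranyl chain at its nucleophilic terminus, would add across the sulfinyl-activated enone double bond of the chiral dihydropyranone A3; loss of sulfenic acid and methoxysilane would aromatise ring A to A5.
- Merits: the stereocentre would come from a well-developed catalytic asymmetric hetero-Diels–Alder reaction, and the geranyl position is fixed by the polarity of the cycloaddition. A5 emerges with the 5- and 7-hydroxyls free, so no phenol discrimination is needed and only one silyl group remains to be removed. In step count and protecting-group economy this road is better than the chosen one.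
- Weak points: A3 is a vinylogous ester and a poor dienophile at a fully substituted α-carbon. Terminally substituted trioxygenated dienes such as A4 are sluggish and hydrolytically labile. The first adduct can expel O1 by β-elimination, which opens ring C and erases C2. The annulation of ring A onto a 2-aryl dihydropyranone would be a new method.
- Comparison: the chosen plan is longer, but its central step belongs to a known reaction class and its stereocentre is never placed β to a newly formed enolate.

**Alternative 3:** The cut is O1–C8a. Zerovalent palladium with a bulky biarylphosphine would couple the (S)-carbinol of A6 with its aryl triflate to give flavan A7.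
- Merits: the carbinol oxygen is the nucleophile, so C2 is not touched and its configuration is retained without any ionisation hazard. In stereochemical fidelity this is better than the Mitsunobu closure of the chosen plan.
- Weak points: oxidative addition into a di-ortho-substituted, electron-rich aryl triflate is slow, and the secondary palladium alkoxide can undergo β-hydride elimination. C4 must be carried as a protected alcohol, so desilylation and oxidation are added after ring closure, before the final deprotection. Placing the triflate on the geranyl-flanked oxygen needs the same phenol discrimination as the chosen plan.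
- Comparison: the chosen plan sets against the cleaner C2 handling a shorter end-game, no oxidation-level detour and a ring-A construction that fixes the geranyl position.

Key step: step 8

## Route

Step 1
Reactants: 1 4'-hydroxyacetophenone
Product: 2 1-[4-(methoxymethoxy)phenyl]ethanone
Conditions: MOMCl, i-Pr2NEt, CH2Cl2, 0 °C to rt
Reagents that add atoms: chloromethyl methyl ether, COCCl
Why: Phenol O-alkylation with an α-chloro ether; the resulting acetal is inert to hydride and amide bases, Grignard reagents, Mg(OMe)2 and fluoride and is cleaved only in the last step.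

Step 2
Reactants: 2 1-[4-(methoxymethoxy)phenyl]ethanone
Product: 3 ethyl 3-[4-(methoxymethoxy)phenyl]-3-oxopropanoate
Conditions: NaH, (EtO)2CO, THF, 65 °C; AcOH quench
Reagents that add atoms: diethyl carbonate, CCOC(=O)OCC
Why: Crossed Claisen condensation of the ketone enolate with a non-enolisable carbonate, driven by formation of the stabilised β-keto ester enolate; the aryl acetal is base-stable.

Step 3
Reactants: 3 ethyl 3-[4-(methoxymethoxy)phenyl]-3-oxopropanoate
Product: 4 ethyl (3R)-3-hydroxy-3-[4-(methoxymethoxy)phenyl]propanoate
Conditions: RuCl(p-cymene)[(R,R)-TsDPEN] (1 mol %), HCO2H/Et3N (5:2), 30 °C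
Reagents that add atoms: none
Why: Noyori–Ikariya asymmetric transfer hydrogenation of an aryl ketone; the (R,R)-TsDPEN ruthenium hydride should deliver hydride to the face that gives (R)-1-arylalkanols (arene–aryl CH–π contact in the six-membered transition state), which sets the carbinol that later becomes C2, and the buffered formic acid medium should leave the acetal intact.

Step 4
Reactants: 4 ethyl (3R)-3-hydroxy-3-[4-(methoxymethoxy)phenyl]propanoate
Product: 5 (3R)-3-hydroxy-N-methoxy-N-methyl-3-[4-(methoxymethoxy)phenyl]propanamide
Conditions: MeNH(OMe)·HCl, i-PrMgCl, THF, −20 to 0 °C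
Reagents that add atoms: N,O-dimethylhydroxylamine hydrochloride, CNOC.Cl
Why: Ester aminolysis by the chloromagnesium amide (Weinreb amide formation); the β-hydroxyl travels as its magnesium alkoxide, which at this temperature should neither retro-aldolise nor eliminate, so the stereocentre is untouched.

Step 5
Reactants: 5 (3R)-3-hydroxy-N-methoxy-N-methyl-3-[4-(methoxymethoxy)phenyl]propanamide
Product: 6 (3R)-3-(tert-butyldimethylsilyloxy)-N-methoxy-N-methyl-3-[4-(methoxymethoxy)phenyl]propanamide
Conditions: TBSCl, imidazole, DMF, rt
Reagents that add atoms: tert-butyldimethylsilyl chloride, CC(C)(C)[Si](C)(C)Cl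
Why: Imidazole-promoted silylation of a secondary alcohol; the alkyl silyl ether blocks retro-aldol cleavage and E1cB dehydration in the later basic steps and, unlike an aryl silyl ether, withstands methoxide.

Step 6
Reactants: 7 triacetic acid lactone (4-hydroxy-6-methyl-2H-pyran-2-one); 8 geraniol
Product: 9 3-[(2E)-3,7-dimethylocta-2,6-dienyl]-4-hydroxy-6-methyl-2H-pyran-2-one
Conditions: Pd(PPh3)4 (5 mol %), 7 in slight excess, toluene, 80 °C
Reagents that add atoms: none
Why: Dehydrative Tsuji–Trost allylation: the acidic pyrone (pKa about 5) activates the allylic hydroxyl on zerovalent palladium and the pyronate attacks the π-geranyl complex through its soft C3 carbon at the unsubstituted terminus, which should give the linear (E) product; O-allyl isomers re-ionise under the catalyst and drain to the C-allyl compound, and the excess of 7 limits double allylation.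

Step 7
Reactants: 9 3-[(2E)-3,7-dimethylocta-2,6-dienyl]-4-hydroxy-6-methyl-2H-pyran-2-one; 6 (3R)-3-(tert-butyldimethylsilyloxy)-N-methoxy-N-methyl-3-[4-(methoxymethoxy)phenyl]propanamide
Product: 11 6-[(4R)-4-(tert-butyldimethylsilyloxy)-4-[4-(methoxymethoxy)phenyl]-2-oxobutyl]-3-[(2E)-3,7-dimethylocta-2,6-dienyl]-4-hydroxy-2H-pyran-2-one, via dilithium pyrone dianion 10 (not isolated)
Conditions: LiN(i-Pr)2 (2.3 equiv), THF, −78 °C; then 6, −78 to −20 °C; aq. NH4Cl, pH 4
Reagents that add atoms: none
Why: Acylation of a dicarbonyl-type dianion at its more basic terminal carbon, as with acetoacetate dianions; the Weinreb chelate holds the tetrahedral adduct until work-up, so no second addition or proton quench by the product occurs, and the β-silyloxy group should tolerate the cold amide-free addition.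

Step 8
Reactants: 11 6-[(4R)-4-(tert-butyldimethylsilyloxy)-4-[4-(methoxymethoxy)phenyl]-2-oxobutyl]-3-[(2E)-3,7-dimethylocta-2,6-dienyl]-4-hydroxy-2H-pyran-2-one
Product: 13 (3R)-3-(tert-butyldimethylsilyloxy)-1-{3-[(2E)-3,7-dimethylocta-2,6-dienyl]-2,4,6-trihydroxyphenyl}-3-[4-(methoxymethoxy)phenyl]propan-1-one, via open-chain methyl triketo ester 12 (not isolated)
Conditions: Mg(OMe)2 (5 equiv), MeOH, 25 to 65 °C; then cold 0.5 M aq. HCl
Reagents that add atoms: none
Why: Methoxide from Mg(OMe)2 adds to the lactone carbonyl of 11 and opens the pyrone to the methyl 3,5,7-triketo ester 12, held as a polyenolate magnesium chelate. In the chelate the methylene between the C5 and C7 ketones (future C4a) is the carbanion and the metal-bound ester carbonyl (future C8a) the electrophile; 6-(enolendo)-exo-trig attack, loss of methoxide and enolisation close ring A as its magnesium phenoxide, which makes the sequence irreversible. The closest known reaction type is the Mg(OMe)2-mediated Claisen-mode cyclisation of 6-(2-oxoalkyl)-4-hydroxy-2-pyrones to acylphloroglucinols, the laboratory counterpart of chalcone-synthase folding. No stereocentre is created: the geranyl-bearing carbon of 12 becomes aromatic C8 and the silyloxy carbinol is a spectator. The step needs Claisen folding to win over the aldol mode (geranyl-bearing carbon onto the C7 ketone) and over re-lactonisation; the geranyl group secures the first, because that aldol adduct has a quaternary carbon, cannot dehydrate to an arene and reverts, while magnesium chelation favours C- over O-acylation. The methylene next to the silyloxy carbon is flanked by only one carbonyl and should stay protonated in the polyanion, so neither an aldol through it nor β-elimination of silanolate should compete, and the saturated side chain cannot close to a racemic flavanone under the basic conditions.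

Step 9
Reactants: 13 (3R)-3-(tert-butyldimethylsilyloxy)-1-{3-[(2E)-3,7-dimethylocta-2,6-dienyl]-2,4,6-trihydroxyphenyl}-3-[4-(methoxymethoxy)phenyl]propan-1-one
Product: 14 (3R)-3-(tert-butyldimethylsilyloxy)-1-{3-[(2E)-3,7-dimethylocta-2,6-dienyl]-2-hydroxy-4,6-bis(methoxymethoxy)phenyl}-3-[4-(methoxymethoxy)phenyl]propan-1-one
Conditions: MOMCl (2.1 equiv), i-Pr2NEt, CH2Cl2, 0 °C
Reagents that add atoms: chloromethyl methyl ether, COCCl
Why: Base-mediated O-alkylation discriminated by acidity and steric access: the unchelated phenol para to the ketone (future 7-OH) should react first and the ortho phenol with a free neighbouring CH (future 5-OH) second, while the ortho phenol wedged between geranyl and the carbonyl stays hydrogen-bonded and free; that one must become O1.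

Step 10
Reactants: 14 (3R)-3-(tert-butyldimethylsilyloxy)-1-{3-[(2E)-3,7-dimethylocta-2,6-dienyl]-2-hydroxy-4,6-bis(methoxymethoxy)phenyl}-3-[4-(methoxymethoxy)phenyl]propan-1-one
Product: 15 (3R)-1-{3-[(2E)-3,7-dimethylocta-2,6-dienyl]-2-hydroxy-4,6-bis(methoxymethoxy)phenyl}-3-hydroxy-3-[4-(methoxymethoxy)phenyl]propan-1-one
Conditions: HF·pyridine, pyridine, THF, 0 °C to rt
Reagents that add atoms: none
Why: Fluoride-mediated desilylation under pyridine-buffered conditions; aryl acetals and alkenes are inert, and the absence of free base avoids E1cB dehydration of the β-hydroxy ketone to a chalcone.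

Step 11
Reactants: 15 (3R)-1-{3-[(2E)-3,7-dimethylocta-2,6-dienyl]-2-hydroxy-4,6-bis(methoxymethoxy)phenyl}-3-hydroxy-3-[4-(methoxymethoxy)phenyl]propan-1-one
Product: 16 (2S)-8-[(2E)-3,7-dimethylocta-2,6-dienyl]-5,7-bis(methoxymethoxy)-2-[4-(methoxymethoxy)phenyl]chroman-4-one
Conditions: PPh3, DIAD, toluene, −20 to 0 °C
Reagents that add atoms: none
Why: Intramolecular Mitsunobu etherification (6-exo-tet): the alkoxyphosphonium ion of the carbinol is displaced by the only free phenol with inversion, so (R)-15 should give (2S)-16; low temperature and a non-polar solvent are chosen so that SN2 closure outruns ionisation of the para-alkoxybenzylic centre, and since the other ring-A oxygens are blocked only the 8-geranyl isomer can form.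

Step 12
Reactants: 16 (2S)-8-[(2E)-3,7-dimethylocta-2,6-dienyl]-5,7-bis(methoxymethoxy)-2-[4-(methoxymethoxy)phenyl]chroman-4-one
Product: 17 sophoraflavanone A, (2S)-8-[(2E)-3,7-dimethylocta-2,6-dienyl]-5,7-dihydroxy-2-(4-hydroxyphenyl)chroman-4-one
Conditions: 3 M aq. HCl, MeOH, 40 °C
Reagents that add atoms: none
Why: Acid-catalysed acetal exchange with methanol; the chelated 5-O-acetal should leave first and the others follow under conditions kept mild and short to spare the geranyl alkenes, and without base ring C is not opened, so C2 keeps its configuration.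

## Compound list

1 | 4'-hydroxyacetophenone | CC(=O)c1ccc(O)cc1 | starting material
2 | 1-[4-(methoxymethoxy)phenyl]ethanone | CC(=O)c1ccc(OCOC)cc1 | intermediate
3 | ethyl 3-[4-(methoxymethoxy)phenyl]-3-oxopropanoate | CCOC(=O)CC(=O)c1ccc(OCOC)cc1 | intermediate
4 | ethyl (3R)-3-hydroxy-3-[4-(methoxymethoxy)phenyl]propanoate | CCOC(=O)C[C@@H](O)c1ccc(OCOC)cc1 | intermediate
5 | (3R)-3-hydroxy-N-methoxy-N-methyl-3-[4-(methoxymethoxy)phenyl]propanamide | CON(C)C(=O)C[C@@H](O)c1ccc(OCOC)cc1 | intermediate
6 | (3R)-3-(tert-butyldimethylsilyloxy)-N-methoxy-N-methyl-3-[4-(methoxymethoxy)phenyl]propanamide | CON(C)C(=O)C[C@@H](O[Si](C)(C)C(C)(C)C)c1ccc(OCOC)cc1 | intermediate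
7 | triacetic acid lactone, 4-hydroxy-6-methyl-2H-pyran-2-one | CC1=CC(O)=CC(=O)O1 | starting material
8 | geraniol, (2E)-3,7-dimethylocta-2,6-dien-1-ol | CC(C)=CCC/C(C)=C/CO | starting material
9 | 3-[(2E)-3,7-dimethylocta-2,6-dienyl]-4-hydroxy-6-methyl-2H-pyran-2-one | CC(C)=CCC/C(C)=C/CC1=C(O)C=C(C)OC1=O | intermediate
10 | dilithium salt of 9, deprotonated at the 4-hydroxyl and the 6-methyl group | CC(C)=CCC/C(C)=C/CC1=C([O-])C=C([CH2-])OC1=O.[Li+].[Li+] | intermediate (not isolated)
11 | 6-[(4R)-4-(tert-butyldimethylsilyloxy)-4-[4-(methoxymethoxy)phenyl]-2-oxobutyl]-3-[(2E)-3,7-dimethylocta-2,6-dienyl]-4-hydroxy-2H-pyran-2-one | CC(C)=CCC/C(C)=C/CC1=C(O)C=C(CC(=O)C[C@@H](O[Si](C)(C)C(C)(C)C)c2ccc(OCOC)cc2)OC1=O | intermediate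
12 | methyl (9R)-9-(tert-butyldimethylsilyloxy)-2-[(2E)-3,7-dimethylocta-2,6-dienyl]-9-[4-(methoxymethoxy)phenyl]-3,5,7-trioxononanoate, as its magnesium chelate, C2 unassigned | CC(C)=CCC/C(C)=C/CC(C(=O)OC)C(=O)CC(=O)CC(=O)C[C@@H](O[Si](C)(C)C(C)(C)C)c1ccc(OCOC)cc1 | intermediate (not isolated)
13 | (3R)-3-(tert-butyldimethylsilyloxy)-1-{3-[(2E)-3,7-dimethylocta-2,6-dienyl]-2,4,6-trihydroxyphenyl}-3-[4-(methoxymethoxy)phenyl]propan-1-one | CC(C)=CCC/C(C)=C/Cc1c(O)cc(O)c(C(=O)C[C@@H](O[Si](C)(C)C(C)(C)C)c2ccc(OCOC)cc2)c1O | intermediate
14 | (3R)-3-(tert-butyldimethylsilyloxy)-1-{3-[(2E)-3,7-dimethylocta-2,6-dienyl]-2-hydroxy-4,6-bis(methoxymethoxy)phenyl}-3-[4-(methoxymethoxy)phenyl]propan-1-one | CC(C)=CCC/C(C)=C/Cc1c(OCOC)cc(OCOC)c(C(=O)C[C@@H](O[Si](C)(C)C(C)(C)C)c2ccc(OCOC)cc2)c1O | intermediate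
15 | (3R)-1-{3-[(2E)-3,7-dimethylocta-2,6-dienyl]-2-hydroxy-4,6-bis(methoxymethoxy)phenyl}-3-hydroxy-3-[4-(methoxymethoxy)phenyl]propan-1-one | CC(C)=CCC/C(C)=C/Cc1c(OCOC)cc(OCOC)c(C(=O)C[C@@H](O)c2ccc(OCOC)cc2)c1O | intermediate
16 | (2S)-8-[(2E)-3,7-dimethylocta-2,6-dienyl]-5,7-bis(methoxymethoxy)-2-[4-(methoxymethoxy)phenyl]chroman-4-one | CC(C)=CCC/C(C)=C/Cc1c(OCOC)cc(OCOC)c2c1O[C@H](c1ccc(OCOC)cc1)CC2=O | intermediate
17 | sophoraflavanone A, (2S)-8-[(2E)-3,7-dimethylocta-2,6-dienyl]-5,7-dihydroxy-2-(4-hydroxyphenyl)chroman-4-one | CC(C)=CCC/C(C)=C/Cc1c(O)cc(O)c2c1O[C@H](c1ccc(O)cc1)CC2=O | target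

## Step count and risk

Total: 12 steps. Longest linear sequence: 11 steps (steps 1–5 and 7–12, from 1); the pyrone branch contributes step 6.

**Step 8 (key step).** The Claisen closure onto an ester that is α-branched by the geranyl group may be slow, so that the opened chain re-lactonises on work-up, fragments by retro-Claisen cleavage or loses silanolate before ring A forms. The fallback introduces geranyl after folding. It sets out from 7 and 6 and returns at 13.
- The dianion of 7 (LiN(i-Pr)2, THF, −78 °C) is acylated with 6 to give 6-[(4R)-4-(tert-butyldimethylsilyloxy)-4-[4-(methoxymethoxy)phenyl]-2-oxobutyl]-4-hydroxy-2H-pyran-2-one F1, the unbranched substrate type for which the Mg(OMe)2 folding is established.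
- Folding of F1 gives (3R)-3-(tert-butyldimethylsilyloxy)-3-[4-(methoxymethoxy)phenyl]-1-(2,4,6-trihydroxyphenyl)propan-1-one F2.
- C-geranylation of F2 with commercial geranyl bromide and DBU in THF, where the two free ring carbons are equivalent, gives 13.

**Step 6.** The π-geranyl palladium intermediate may lose positional or geometric integrity (attack at the tertiary terminus, E to Z isomerisation, diene formation by β-hydride loss), or the pyrone may be allylated twice. The fallback builds the pyrone around an SN2-installed geranyl group. It sets out from 8 and returns at 9.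
- 8 is converted with PBr3 (Et2O, −10 °C) into geranyl bromide F3.
- The sodium enolate of methyl acetoacetate (NaH, THF) is alkylated with F3 to give methyl (4E)-2-acetyl-5,9-dimethyldeca-4,8-dienoate F4.
- The dianion of F4 (NaH, then n-BuLi, THF, 0 °C) is acetylated at its terminal carbon with N-methoxy-N-methylacetamide to give methyl 2-[(2E)-3,7-dimethylocta-2,6-dienyl]-3,5-dioxohexanoate F5.
- F5 lactonises with DBU in refluxing toluene to 9.

**Step 7.** Proton transfer from the amide α-methylene to the dianion, followed by loss of silanolate, or simply sluggish addition to the hindered amide, may replace C-acylation. The fallback is an aldol addition followed by oxidation. It sets out from 6 and 9 and returns at 11.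
- 6 is reduced with i-Bu2AlH (THF, −78 °C) to (3R)-3-(tert-butyldimethylsilyloxy)-3-[4-(methoxymethoxy)phenyl]propanal F6.
- Dianion 10, made from 9 as in step 7, adds to F6 to give 6-[(4R)-4-(tert-butyldimethylsilyloxy)-2-hydroxy-4-[4-(methoxymethoxy)phenyl]butyl]-3-[(2E)-3,7-dimethylocta-2,6-dienyl]-4-hydroxy-2H-pyran-2-one F7 as a mixture of carbinol epimers.
- Oxidation of F7 with Dess–Martin periodinane gives 11.

**Step 9.** Site selection between the two ortho phenols may be poor, or protection may run on to the tris-ether; the wrong isomer would lead into the 6-geranyl series. The fallback protects before the ring carries geranyl, when the two ortho phenols are equivalent. It sets out from 7 and 6 and returns at 14.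
- The geranyl-free pyrone F1 and the geranyl-free acylphloroglucinol F2 are made as in the fallback to step 8.
- F2 with MOMCl (2 equiv) and i-Pr2NEt gives (3R)-3-(tert-butyldimethylsilyloxy)-1-[2-hydroxy-4,6-bis(methoxymethoxy)phenyl]-3-[4-(methoxymethoxy)phenyl]propan-1-one F8.
- Ortho C-geranylation of the sodium phenoxide of F8 (NaH, toluene, geranyl bromide) gives 14. The only free carbon ortho to the phenoxide oxygen is the required one; O-alkylation is the expected competitor.

**Step 11.** Ionisation of the para-alkoxybenzylic oxyphosphonium ion would erode the configuration at C2, and elimination to the chalcone would open a racemic path. The fallback is a kinetic resolution. It sets out from 16 of eroded enantiomeric purity and returns at 16.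
- 16 is treated with RuCl(p-cymene)[(R,R)-TsDPEN] in HCO2H/Et3N. By the aryl-ketone facial rule this catalyst forms (4R)-carbinols and should therefore consume the (2R)-ketone through the cis pathway.
- This gives (2R,4R)-8-[(2E)-3,7-dimethylocta-2,6-dienyl]-5,7-bis(methoxymethoxy)-2-[4-(methoxymethoxy)phenyl]chroman-4-ol F9, which is separated from unreacted (2S)-16.

## Further compounds

F1 | step 8 | 6-[(4R)-4-(tert-butyldimethylsilyloxy)-4-[4-(methoxymethoxy)phenyl]-2-oxobutyl]-4-hydroxy-2H-pyran-2-one | O=C1C=C(O)C=C(CC(=O)C[C@@H](O[Si](C)(C)C(C)(C)C)c2ccc(OCOC)cc2)O1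
F2 | step 8 | (3R)-3-(tert-butyldimethylsilyloxy)-3-[4-(methoxymethoxy)phenyl]-1-(2,4,6-trihydroxyphenyl)propan-1-one | O=C(C[C@@H](O[Si](C)(C)C(C)(C)C)c1ccc(OCOC)cc1)c1c(O)cc(O)cc1O
F3 | step 6 | geranyl bromide, (2E)-1-bromo-3,7-dimethylocta-2,6-diene | CC(C)=CCC/C(C)=C/CBr
F4 | step 6 | methyl (4E)-2-acetyl-5,9-dimethyldeca-4,8-dienoate | CC(C)=CCC/C(C)=C/CC(C(C)=O)C(=O)OC
F5 | step 6 | methyl 2-[(2E)-3,7-dimethylocta-2,6-dienyl]-3,5-dioxohexanoate | CC(C)=CCC/C(C)=C/CC(C(=O)OC)C(=O)CC(C)=O
F6 | step 7 | (3R)-3-(tert-butyldimethylsilyloxy)-3-[4-(methoxymethoxy)phenyl]propanal | O=CC[C@@H](O[Si](C)(C)C(C)(C)C)c1ccc(OCOC)cc1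
F7 | step 7 | 6-[(4R)-4-(tert-butyldimethylsilyloxy)-2-hydroxy-4-[4-(methoxymethoxy)phenyl]butyl]-3-[(2E)-3,7-dimethylocta-2,6-dienyl]-4-hydroxy-2H-pyran-2-one, both epimers at the new carbinol | CC(C)=CCC/C(C)=C/CC1=C(O)C=C(CC(O)C[C@@H](O[Si](C)(C)C(C)(C)C)c2ccc(OCOC)cc2)OC1=O
F8 | step 9 | (3R)-3-(tert-butyldimethylsilyloxy)-1-[2-hydroxy-4,6-bis(methoxymethoxy)phenyl]-3-[4-(methoxymethoxy)phenyl]propan-1-one | COCOc1cc(O)c(C(=O)C[C@@H](O[Si](C)(C)C(C)(C)C)c2ccc(OCOC)cc2)c(OCOC)c1
F9 | step 11 | (2R,4R)-8-[(2E)-3,7-dimethylocta-2,6-dienyl]-5,7-bis(methoxymethoxy)-2-[4-(methoxymethoxy)phenyl]chroman-4-ol | CC(C)=CCC/C(C)=C/Cc1c(OCOC)cc(OCOC)c2c1O[C@@H](c1ccc(OCOC)cc1)C[C@H]2O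
A1 | alternative 1 | (3S)-3-{3,5-bis(tert-butyldimethylsilyloxy)-2-[(2E)-3,7-dimethylocta-2,6-dienyl]phenoxy}-3-[4-(pivaloyloxy)phenyl]propanoic acid | CC(C)=CCC/C(C)=C/Cc1c(O[Si](C)(C)C(C)(C)C)cc(O[Si](C)(C)C(C)(C)C)cc1O[C@H](c1ccc(OC(=O)C(C)(C)C)cc1)CC(=O)O
A2 | alternative 1 | (2S)-8-geranyl-5,7-bis(tert-butyldimethylsilyloxy)-4'-pivaloyloxyflavanone | CC(C)=CCC/C(C)=C/Cc1c(O[Si](C)(C)C(C)(C)C)cc(O[Si](C)(C)C(C)(C)C)c2c1O[C@H](c1ccc(OC(=O)C(C)(C)C)cc1)CC2=O
A3 | alternative 2 | (2S)-2-[4-(tert-butyldimethylsilyloxy)phenyl]-5-(phenylsulfinyl)-2,3-dihydro-4H-pyran-4-one, sulfur configuration unassigned | O=C1C[C@@H](c2ccc(O[Si](C)(C)C(C)(C)C)cc2)OC=C1S(=O)c1ccccc1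
A4 | alternative 2 | (6E)-1-methoxy-7,11-dimethyl-1,3-bis(trimethylsilyloxy)dodeca-1,3,6,10-tetraene | COC(O[Si](C)(C)C)=CC(O[Si](C)(C)C)=CC/C=C(\C)CCC=C(C)C
A5 | alternative 2 | (2S)-8-geranylnaringenin 4'-tert-butyldimethylsilyl ether | CC(C)=CCC/C(C)=C/Cc1c(O)cc(O)c2c1O[C@H](c1ccc(O[Si](C)(C)C(C)(C)C)cc1)CC2=O
A6 | alternative 3 | (1S)-3-(tert-butyldimethylsilyloxy)-3-{3-[(2E)-3,7-dimethylocta-2,6-dienyl]-4,6-bis(methoxymethoxy)-2-(trifluoromethylsulfonyloxy)phenyl}-1-[4-(methoxymethoxy)phenyl]propan-1-ol, either epimer at the silyloxy carbon | CC(C)=CCC/C(C)=C/Cc1c(OCOC)cc(OCOC)c(C(C[C@H](O)c2ccc(OCOC)cc2)O[Si](C)(C)C(C)(C)C)c1OS(=O)(=O)C(F)(F)F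
A7 | alternative 3 | (2S)-4-(tert-butyldimethylsilyloxy)-8-geranyl-5,7,4'-tris(methoxymethoxy)flavan, either C4 epimer | CC(C)=CCC/C(C)=C/Cc1c(OCOC)cc(OCOC)c2c1O[C@H](c1ccc(OCOC)cc1)CC2O[Si](C)(C)C(C)(C)C
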